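**Plan**

- Retrosynthesis first cuts the 4'-O–Si bond, then the two bonds of the dimethylpyran on ring B (O2'–CMe2 and C3'–CH=), which leads back through an aryl 1,1-dimethylpropargyl ether to a 2'-hydroxyisoflavan.
- Enabling feature: O2' of ring B and C4 of the chroman are the two ends of the chain O2'–C2'–C1'–C3–C4. Joining them gives a five-membered ring cis-fused to the pyran ring, so the isoflavan is a cis-pterocarpan lacking its benzylic C4–O bond (C3 = 6a, C4 = 11a).
- That dihydrofuran ring is cut at C3–C1' and C4–O2' together, giving 5,7-dimethoxy-6-prenyl-2H-chromene and a 2-iodophenol silylated on the oxygen para to iodine. The chromene goes back through its aryl propargyl ether to 3,5-dimethoxy-4-prenylphenol and 1,3-dimethoxybenzene.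
- Forward ring order: ring A is prenylated and hydroxylated, the 2H-pyran is closed, the temporary dihydrofuran ring is closed in the palladium oxyarylation that also attaches ring B, lithium in ammonia opens it again, and the dimethylpyran is fused to ring B last.
- Stereochemistry: the chiral ligand on palladium sets C3 in the carbopalladation (6aR). The second centre (11aR, cis) follows from the tether and is erased in the reductive opening, which leaves C3 as R.

Key step: step 6

Assumption: (R)-BINAP is taken to direct the aryl group to the alkene face that gives 6aR; if the sense proves opposite, (S)-BINAP is used and nothing else changes.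

Remark: the ring-B oxygen para to iodine is carried as a triisopropylsilyl ether, because it has to pass Ag2CO3, lithium in ammonia, DBU and 140 °C before fluoride removes it.

**Route**

Step 1
Reactants: 1 1,3-dimethoxybenzene; 2 prenyl bromide (1-bromo-3-methylbut-2-ene)
Product: 4 1,3-dimethoxy-2-(3-methylbut-2-en-1-yl)benzene, via 2,6-dimethoxyphenyllithium 3 (not isolated)
Conditions: n-BuLi (1.1 equiv), THF, 0 °C to rt; then 2, –78 °C to rt
Reagents that add atoms: n-butyllithium, [Li]CCCC (the lithium of 3 only); prenyl bromide 2, CC(C)=CCBr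
Why: Directed ortho-metalation removes the proton flanked by both methoxy groups, and the aryllithium is then alkylated at the primary carbon of the allylic bromide (SN2), the standard entry to 2-alkylresorcinol dimethyl ethers.

Step 2
Reactants: 4 1,3-dimethoxy-2-(3-methylbut-2-en-1-yl)benzene
Product: 6 3,5-dimethoxy-4-(3-methylbut-2-en-1-yl)phenol, via arylboronic acid pinacol ester 5 (not isolated)
Conditions: [Ir(OMe)(cod)]2 (1.5 mol %), 4,4'-di-tert-butyl-2,2'-bipyridine (3 mol %), B2pin2 (1.0 equiv), THF, 60 °C; then aq. H2O2, NaOH, 0 °C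
Reagents that add atoms: bis(pinacolato)diboron, CC1(C)OB(OC1(C)C)B1OC(C)(C)C(C)(C)O1 (the boryl group of 5 only); hydrogen peroxide, OO (the phenol oxygen of 6)
Why: Iridium-catalysed C–H borylation is sterically governed and should take the only ring C–H without an ortho substituent (C5, meta to both methoxy groups), the hindered trisubstituted alkene being a poor hydroboration partner, and alkaline peroxide then turns C–B into C–OH at the same carbon (one-pot borylation/oxidation to a 3,5-disubstituted phenol).

Step 3
Reactants: 6 3,5-dimethoxy-4-(3-methylbut-2-en-1-yl)phenol; 7 propargyl bromide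
Product: 8 1,3-dimethoxy-2-(3-methylbut-2-en-1-yl)-5-(prop-2-yn-1-yloxy)benzene
Conditions: K2CO3, acetone, reflux
Reagents that add atoms: propargyl bromide 7, C#CCBr
Why: Williamson etherification of the phenoxide with a primary propargylic bromide.

Step 4
Reactants: 8 1,3-dimethoxy-2-(3-methylbut-2-en-1-yl)-5-(prop-2-yn-1-yloxy)benzene
Product: 9 5,7-dimethoxy-6-(3-methylbut-2-en-1-yl)-2H-chromene
Conditions: N,N-diethylaniline, 200 °C
Reagents that add atoms: none
Why: Thermal aryl propargyl ether Claisen rearrangement, followed in the same pot by hydrogen shift and oxa-6π electrocyclisation, gives the 2H-chromene, and because the two ortho positions of 8 are equivalent by symmetry only one chromene can form.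

Step 5
Reactants: 10 4-iodoresorcinol; 11 triisopropylsilyl chloride
Product: 12 2-iodo-5-(triisopropylsilyloxy)phenol
Conditions: TIPSCl (1.0 equiv), imidazole, DMF, 0 °C
Reagents that add atoms: triisopropylsilyl chloride 11, CC(C)[Si](Cl)(C(C)C)C(C)C
Why: Sterically controlled mono-O-silylation with a bulky chlorosilane should go to the hydroxyl para to iodine, since the other hydroxyl is shielded by the ortho iodine atom.

Step 6
Reactants: 9 5,7-dimethoxy-6-(3-methylbut-2-en-1-yl)-2H-chromene (1.2 equiv); 12 2-iodo-5-(triisopropylsilyloxy)phenol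
Product: 13 (6aR,11aR)-1,3-dimethoxy-2-(3-methylbut-2-en-1-yl)-9-(triisopropylsilyloxy)pterocarpan (cis-fused)
Conditions: Pd2(dba)3 (5 mol %), (R)-BINAP (12 mol %), Ag2CO3 (1.5 equiv), acetone, 55 °C
Reagents that add atoms: none
Why: Proposed new method: zerovalent palladium inserts into the C–I bond of 12, Ag2CO3 removes iodide to leave a cationic (R)-BINAP arylpalladium species, and syn-carbopalladation of C3=C4 of 9 places the aryl group on C3 and palladium on benzylic C4, where no syn β-hydrogen exists (the C3 hydrogen is anti to palladium), so the phenoxide takes C4 by C–O reductive elimination from a six-membered oxapalladacycle, a 5-exo-tet closure of the dihydrofuran ring. The closest known reactions are the racemic Pd(OAc)2/Ag2CO3 oxyarylation of 2H-chromenes with ortho-iodophenols to cis-pterocarpans and the BINAP-controlled cationic asymmetric Heck arylation of cyclic alkenes with aryl iodides and silver salts; letting a chiral bisphosphine choose the alkene face within an oxyarylation is the unproven element. C6a (the later C3) is set in the insertion step by the ligand, which has to deliver the aryl group to the face that gives 6aR. C11a is set by the substrate: aryl and palladium add syn and the two-atom tether lets the oxygen reach C4 only on the face that carries the aryl group, so the ring fusion must be cis (11aR). The step needs regioselectivity (aryl to C3), secured by the benzylic palladium at C4 that the electron-rich ring A stabilises, and chemoselectivity for the conjugated cis-disubstituted chromene alkene over the prenyl alkene, secured by the low reactivity of unactivated trisubstituted alkenes in intermolecular carbopalladation.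

Step 7
Reactants: 13 (6aR,11aR)-1,3-dimethoxy-2-(3-methylbut-2-en-1-yl)-9-(triisopropylsilyloxy)pterocarpan
Product: 14 (3R)-2'-hydroxy-5,7-dimethoxy-6-(3-methylbut-2-en-1-yl)-4'-(triisopropylsilyloxy)isoflavan
Conditions: Li (4 equiv), liq. NH3/THF, –78 °C, short contact; then solid NH4Cl
Reagents that add atoms: none
Why: Dissolving-metal (Birch-type) hydrogenolysis of the benzylic aryl ether breaks the C11a–O bond by electron transfer to a phenoxide and a benzylic anion that ammonia protonates, which removes the C11a centre while C6a (now C3, R) is not involved, and the isolated trisubstituted alkene, the electron-rich rings and the silyl ether are expected to survive the brief exposure without an added alcohol.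

Step 8
Reactants: 14 (3R)-2'-hydroxy-5,7-dimethoxy-6-(3-methylbut-2-en-1-yl)-4'-(triisopropylsilyloxy)isoflavan; 15 3-chloro-3-methylbut-1-yne
Product: 16 (3R)-5,7-dimethoxy-2'-(2-methylbut-3-yn-2-yloxy)-6-(3-methylbut-2-en-1-yl)-4'-(triisopropylsilyloxy)isoflavan
Conditions: DBU, CuCl2 (1 mol %), MeCN, 0 °C
Reagents that add atoms: 3-chloro-3-methylbut-1-yne 15, CC(C)(Cl)C#C
Why: Copper-catalysed O-alkylation of a phenol with a tertiary propargylic chloride (substitution through a copper acetylide-derived electrophile) should give the hindered aryl 1,1-dimethylpropargyl ether under conditions mild enough for the aryl silyl ether.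

Step 9
Reactants: 16 (3R)-5,7-dimethoxy-2'-(2-methylbut-3-yn-2-yloxy)-6-(3-methylbut-2-en-1-yl)-4'-(triisopropylsilyloxy)isoflavan
Product: 17 O-triisopropylsilyl kanzonol I: (3R)-3-[2,2-dimethyl-5-(triisopropylsilyloxy)-2H-chromen-8-yl]-5,7-dimethoxy-6-(3-methylbut-2-en-1-yl)chroman
Conditions: o-xylene, 140 °C
Reagents that add atoms: none
Why: The aromatic propargyl Claisen rearrangement can lead to a rearomatisable intermediate only at C3', the single free ortho position of the 2'-oxygen (attack at substituted C1' reverts), and hydrogen shift plus oxa-6π electrocyclisation then close the 2,2-dimethyl-2H-pyran on ring B with its oxygen on C2'.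

Step 10
Reactants: 17 O-triisopropylsilyl kanzonol I
Product: 18 Kanzonol I: 8-[(3R)-5,7-dimethoxy-6-(3-methylbut-2-en-1-yl)chroman-3-yl]-2,2-dimethyl-2H-chromen-5-ol
Conditions: TBAF, AcOH, THF, 0 °C
Reagents that add atoms: none
Why: Fluoride-driven cleavage of the aryl silyl ether, buffered with acetic acid, should free the 4'-phenol without touching the chromene, the prenyl group or C3.

**Compound list**

1 | 1,3-dimethoxybenzene | COc1cccc(OC)c1 | starting material
2 | prenyl bromide (1-bromo-3-methylbut-2-ene) | CC(C)=CCBr | starting material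
3 | 2,6-dimethoxyphenyllithium | [Li]c1c(OC)cccc1OC | intermediate
4 | 1,3-dimethoxy-2-(3-methylbut-2-en-1-yl)benzene | COc1cccc(OC)c1CC=C(C)C | intermediate
5 | 2-[3,5-dimethoxy-4-(3-methylbut-2-en-1-yl)phenyl]-4,4,5,5-tetramethyl-1,3,2-dioxaborolane | COc1cc(B2OC(C)(C)C(C)(C)O2)cc(OC)c1CC=C(C)C | intermediate
6 | 3,5-dimethoxy-4-(3-methylbut-2-en-1-yl)phenol | COc1cc(O)cc(OC)c1CC=C(C)C | intermediate
7 | propargyl bromide | C#CCBr | starting material
8 | 1,3-dimethoxy-2-(3-methylbut-2-en-1-yl)-5-(prop-2-yn-1-yloxy)benzene | COc1cc(OCC#C)cc(OC)c1CC=C(C)C | intermediate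
9 | 5,7-dimethoxy-6-(3-methylbut-2-en-1-yl)-2H-chromene | COc1cc2c(c(OC)c1CC=C(C)C)C=CCO2 | intermediate
10 | 4-iodoresorcinol | Oc1ccc(I)c(O)c1 | starting material
11 | triisopropylsilyl chloride | CC(C)[Si](Cl)(C(C)C)C(C)C | starting material
12 | 2-iodo-5-(triisopropylsilyloxy)phenol | Oc1cc(O[Si](C(C)C)(C(C)C)C(C)C)ccc1I | intermediate
13 | (6aR,11aR)-1,3-dimethoxy-2-(3-methylbut-2-en-1-yl)-9-(triisopropylsilyloxy)pterocarpan, cis-fused | COc1cc2c(c(OC)c1CC=C(C)C)[C@@H]3Oc4cc(O[Si](C(C)C)(C(C)C)C(C)C)ccc4[C@@H]3CO2 | intermediate
14 | (3R)-2'-hydroxy-5,7-dimethoxy-6-(3-methylbut-2-en-1-yl)-4'-(triisopropylsilyloxy)isoflavan | COc1cc2c(c(OC)c1CC=C(C)C)C[C@H](c1ccc(O[Si](C(C)C)(C(C)C)C(C)C)cc1O)CO2 | intermediate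
15 | 3-chloro-3-methylbut-1-yne | CC(C)(Cl)C#C | starting material
16 | (3R)-5,7-dimethoxy-2'-(2-methylbut-3-yn-2-yloxy)-6-(3-methylbut-2-en-1-yl)-4'-(triisopropylsilyloxy)isoflavan | COc1cc2c(c(OC)c1CC=C(C)C)C[C@H](c1ccc(O[Si](C(C)C)(C(C)C)C(C)C)cc1OC(C)(C)C#C)CO2 | intermediate
17 | O-triisopropylsilyl kanzonol I, (3R)-3-[2,2-dimethyl-5-(triisopropylsilyloxy)-2H-chromen-8-yl]-5,7-dimethoxy-6-(3-methylbut-2-en-1-yl)chroman | COc1cc2c(c(OC)c1CC=C(C)C)C[C@H](c1ccc(O[Si](C(C)C)(C(C)C)C(C)C)c3c1OC(C)(C)C=C3)CO2 | intermediate
18 | Kanzonol I, 8-[(3R)-5,7-dimethoxy-6-(3-methylbut-2-en-1-yl)chroman-3-yl]-2,2-dimethyl-2H-chromen-5-ol | COc1cc2c(c(OC)c1CC=C(C)C)C[C@H](c1ccc(O)c3c1OC(C)(C)C=C3)CO2 | target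

**Count**

Total step count: 10.
Longest linear sequence: 9 steps (1 to 18 through steps 1, 2, 3, 4, 6, 7, 8, 9 and 10); step 5 supplies the second fragment.

**Steps most likely to fail**

Step 6 (carries the label). The chiral bisphosphine may discriminate poorly between the two faces of the chromene, or may slow the insertion so far that reduction of the C–I bond of 12 takes over. The fallback uses known chemistry and trades catalytic enantiocontrol for resolution. It sets out from 9 and 12: the oxyarylation is run with an achiral catalyst (Pd(OAc)2, PPh3, Ag2CO3, acetone, reflux) to the racemic cis-pterocarpan F1. Lithium in ammonia, as in step 7, opens this to the racemic phenol F2. The enantiomers of F2 are separated by preparative chromatography on a chiral stationary phase (cellulose tris(3,5-dimethylphenylcarbamate)); the (R) enantiomer is 14, where the route is rejoined.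

Step 7. Over-reduction or base damage in ammonia may occur: migration of the prenyl double bond into conjugation, partial reduction of a ring, or loss of the silyl group to lithium amide. The fallback sets out from 13 and breaks the C11a–O bond heterolytically instead of by electron transfer. BF3·OEt2 with a large excess of Et3SiH in CH2Cl2 at –78 °C ionises the benzylic ether to a cation stabilised by the three oxygen substituents of ring A, and the silane delivers hydride (ionic hydrogenation of a benzylic ether). A cold quench with Et3N should give 14 directly, where the route is rejoined. The excess of silane is there so that hydride capture outruns loss of the C3 proton. No new compound is made.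

Step 2. The iridium boryl species, or the pinacolborane formed alongside, may hydroborate or isomerise the prenyl double bond. The fallback installs the oxygen before the alkene and sets out from 1. The same borylation/oxidation on the alkene-free arene should give, via 2-(3,5-dimethoxyphenyl)-4,4,5,5-tetramethyl-1,3,2-dioxaborolane F3, 3,5-dimethoxyphenol F4 (which can also be bought). TIPSCl and imidazole convert it into (3,5-dimethoxyphenoxy)triisopropylsilane F5. n-BuLi in THF at 0 °C lithiates between the two methoxy groups to [2,6-dimethoxy-4-(triisopropylsilyloxy)phenyl]lithium F6, which 2 alkylates to [3,5-dimethoxy-4-(3-methylbut-2-en-1-yl)phenoxy]triisopropylsilane F7. TBAF then returns phenol 6, where the route is rejoined.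

**Further compounds**

F1 | step 6 | racemic cis-pterocarpan (13 together with its enantiomer) | COc1cc2c(c(OC)c1CC=C(C)C)[C@@H]3Oc4cc(O[Si](C(C)C)(C(C)C)C(C)C)ccc4[C@@H]3CO2.COc1cc2c(c(OC)c1CC=C(C)C)[C@H]3Oc4cc(O[Si](C(C)C)(C(C)C)C(C)C)ccc4[C@H]3CO2
F2 | step 6 | racemic 2'-hydroxy-5,7-dimethoxy-6-(3-methylbut-2-en-1-yl)-4'-(triisopropylsilyloxy)isoflavan (14 together with its enantiomer) | COc1cc2c(c(OC)c1CC=C(C)C)C[C@H](c1ccc(O[Si](C(C)C)(C(C)C)C(C)C)cc1O)CO2.COc1cc2c(c(OC)c1CC=C(C)C)C[C@@H](c1ccc(O[Si](C(C)C)(C(C)C)C(C)C)cc1O)CO2
F0 | step 7 | none | none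
F3 | step 2 | 2-(3,5-dimethoxyphenyl)-4,4,5,5-tetramethyl-1,3,2-dioxaborolane | COc1cc(OC)cc(B2OC(C)(C)C(C)(C)O2)c1
F4 | step 2 | 3,5-dimethoxyphenol | COc1cc(O)cc(OC)c1
F5 | step 2 | (3,5-dimethoxyphenoxy)triisopropylsilane | COc1cc(O[Si](C(C)C)(C(C)C)C(C)C)cc(OC)c1
F6 | step 2 | [2,6-dimethoxy-4-(triisopropylsilyloxy)phenyl]lithium | [Li]c1c(OC)cc(O[Si](C(C)C)(C(C)C)C(C)C)cc1OC
F7 | step 2 | [3,5-dimethoxy-4-(3-methylbut-2-en-1-yl)phenoxy]triisopropylsilane | COc1cc(O[Si](C(C)C)(C(C)C)C(C)C)cc(OC)c1CC=C(C)C
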